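The route rests on cutting the two aryl–CH2 bonds that join the prenyl chains to C6 and C8 of ring A and tracing both carbon substituents back to allyl ethers on O5 and O7. In ring A, C6 and C8 are the only unsubstituted carbons; C6 is ortho to O5 and O7, C8 is ortho to O7 and para to O5, so one thermal double Claisen rearrangement of a (2S)-5,7-bis(allyloxy)flavanone can place the allyl groups nowhere else. The precursor carries the finished chromene ring B with its 2'-oxygen masked as a methoxymethyl ether and C2 already set by rhodium-catalysed asymmetric arylation of 5,7-bis(allyloxy)chromone; cross-metathesis later turns allyl into prenyl.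

Key step: step 9

Structure check: C2 of the target, of the key-step precursor 18 and of its product 21 is S in each case (O1 > aryl carbon > C3 > H). Ring B is a 7-oxygenated 2,2-dimethyl-2H-chromen-6-yl unit throughout, and no structural correction is required.

Design note: the ring B phenol stays capped as its MOM ether during the heating, because a free 2'-hydroxyl on this electron-rich benzylic centre would invite opening of ring C. The MOM group is removed before the metathesis, not after it, so that acid never meets a prenyl group next to a free phenol.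

Assumption: the (S,S)-enantiomer of the diene ligand is taken to deliver the aryl group to the Re face of C2 of the chromone (priorities O1 > C3 > H), by analogy with the sense of addition to cyclic enones. Should the sense be opposite for this ortho-substituted aryl group, the (R,R)-diene is used in an otherwise unchanged step 8.

Step 1
Reactants: 1 2,4,6-trihydroxyacetophenone; 2 allyl bromide
Product: 3 1-[2,4-bis(allyloxy)-6-hydroxyphenyl]ethan-1-one
Conditions: 2 (2.1 equiv), K2CO3 (2.2 equiv), acetone, reflux
Reagents that add atoms: none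
Why: Williamson etherification should stop after two O-allylations because the remaining hydroxyl is locked in a strong hydrogen bond to the acetyl carbonyl and is far less nucleophilic under K2CO3 in acetone.

Step 2
Reactants: 3 1-[2,4-bis(allyloxy)-6-hydroxyphenyl]ethan-1-one; 4 N,N-dimethylformamide dimethyl acetal
Product: 6 5,7-bis(allyloxy)-4H-chromen-4-one, via enaminone 5 (not isolated)
Conditions: 4 (3 equiv, neat), 95 °C; then conc. aq HCl, CH2Cl2, 40 °C
Reagents that add atoms: none
Why: Condensation of the methyl ketone with the amide acetal gives the β-dimethylamino enone, and acid then drives intramolecular conjugate addition of the phenol with loss of dimethylamine (enaminone chromone synthesis), conditions under which allyl aryl ethers are inert.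

Step 3
Reactants: 7 4-bromoresorcinol; 8 3-methylbut-2-enoic acid
Product: 10 6-bromo-7-hydroxy-2,2-dimethylchroman-4-one, via aryl enone 9 (not isolated)
Conditions: P4O10 in MeSO3H (1:10 w/w), 70 °C
Reagents that add atoms: none
Why: Friedel–Crafts acylation should occur at C6 of the resorcinol (para to one hydroxyl, ortho to the other, with C2 hindered and C4 blocked by bromine), after which the ortho hydroxyl closes the pyranone by oxa-Michael addition to the β,β-dimethyl enone.

Step 4
Reactants: 10 6-bromo-7-hydroxy-2,2-dimethylchroman-4-one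
Product: 11 6-bromo-7-(methoxymethoxy)-2,2-dimethylchroman-4-one
Conditions: MOMCl, i-Pr2NEt, CH2Cl2, 0 °C to rt
Reagents that add atoms: chloromethyl methyl ether, COCCl
Why: O-alkylation of the acidic phenol with the reactive α-chloro ether gives the MOM acetal, which removes the phenoxide that would otherwise deactivate the ketone towards hydride and open an over-reduction path through a quinone methide.

Step 5
Reactants: 11 6-bromo-7-(methoxymethoxy)-2,2-dimethylchroman-4-one
Product: 12 racemic 6-bromo-7-(methoxymethoxy)-2,2-dimethylchroman-4-ol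
Conditions: NaBH4, MeOH, 0 °C to rt
Reagents that add atoms: none
Why: Borohydride 1,2-reduction of the aryl ketone leaves the aryl bromide and the acetal untouched, and the racemic carbinol centre is of no consequence because it is destroyed in the next step.

Step 6
Reactants: 12 racemic 6-bromo-7-(methoxymethoxy)-2,2-dimethylchroman-4-ol
Product: 14 6-bromo-7-(methoxymethoxy)-2,2-dimethyl-2H-chromene, via mesylate 13 (not isolated)
Conditions: MsCl, Et3N (4 equiv), CH2Cl2, 0 °C to 40 °C
Reagents that add atoms: none
Why: The benzylic mesylate, activated by the para and ortho ring oxygens, should ionise and eliminate under amine base to the conjugated chromene (sulfonate elimination), which avoids the protic acid that would endanger the MOM ether.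

Step 7
Reactants: 14 6-bromo-7-(methoxymethoxy)-2,2-dimethyl-2H-chromene
Product: 17 [7-(methoxymethoxy)-2,2-dimethyl-2H-chromen-6-yl]boronic acid, via aryllithium 15 (not isolated), via lithium triisopropoxyborate 16 (not isolated)
Conditions: n-BuLi, THF, −78 °C; B(OiPr)3, −78 °C to rt; 1 M aq HCl to pH 5, 0 °C
Reagents that add atoms: triisopropyl borate, CC(C)OB(OC(C)C)OC(C)C; water, O
Why: Bromine–lithium exchange is faster than any deprotonation at −78 °C and is assisted by the neighbouring MOM oxygen, the aryllithium is trapped by the borate ester, and brief hydrolysis at pH 5 frees the boronic acid without cleaving the acetal.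

Step 8
Reactants: 6 5,7-bis(allyloxy)-4H-chromen-4-one; 17 [7-(methoxymethoxy)-2,2-dimethyl-2H-chromen-6-yl]boronic acid
Product: 18 (2S)-5,7-bis(allyloxy)-2-[7-(methoxymethoxy)-2,2-dimethyl-2H-chromen-6-yl]chroman-4-one
Conditions: [Rh(C2H4)2Cl]2 (2.5 mol %), (S,S)-2,5-diphenylbicyclo[2.2.2]octa-2,5-diene (5.5 mol %), 17 (2.5 equiv), aq KOH (0.1 equiv), toluene/H2O (10:1), 40 °C
Reagents that add atoms: none
Why: In this Hayashi–Miyaura conjugate addition the aryl group passes from boron to rhodium, the chromone C2=C3 bond inserts into the Rh–aryl bond inside the C2-symmetric diene pocket so that the aryl group is delivered to the Re face of C2 and sets the 2S centre, and protonolysis of the rhodium enolate by water releases the flavanone while the low base loading limits ring opening.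

Step 9
Reactants: 18 (2S)-5,7-bis(allyloxy)-2-[7-(methoxymethoxy)-2,2-dimethyl-2H-chromen-6-yl]chroman-4-one
Product: 21 (2S)-6,8-diallyl-5,7-dihydroxy-2-[7-(methoxymethoxy)-2,2-dimethyl-2H-chromen-6-yl]chroman-4-one, via 6-allyl-5-hydroxy isomer 19 (not isolated), via 8-allyl-7-hydroxy isomer 20 (not isolated)
Conditions: 1,2-dichlorobenzene (degassed, 0.05 M), 190 °C, sealed tube, argon
Reagents that add atoms: none
Why: Each allyl aryl ether undergoes a concerted suprafacial [3,3]-sigmatropic (aromatic Claisen) shift through a chair-like transition state to an ortho-cyclohexadienone, and tautomerisation to the phenol makes each shift irreversible, the new 5-hydroxyl gaining a hydrogen bond to the C4 carbonyl. The closest known reaction type is the thermal Claisen and Claisen–Cope rearrangement of 5- and 7-allyloxy chromanones, flavanones and flavones. No ring is closed and no stereocentre is created; only the C6–CH2 and C8–CH2 bonds are formed. The selectivity required is regiochemical and ring A secures it, because C6 (ortho to O5 and O7) and C8 (ortho to O7, para to O5) are its only unsubstituted carbons, so the O5 allyl group can reach C6 and the O7 allyl group C8 or C6. Should an allyl group arrive at a carbon that is already substituted, the resulting dienone cannot enolise and either hands the group on by a Cope shift or returns it, and because an unsubstituted allyl group is unchanged by allylic inversion every pathway should drain into 21 through 19 or 20. The C2 configuration is expected to hold because the medium contains no base to promote retro-oxa-Michael opening of ring C and the ring B oxygen remains capped as its methoxymethyl ether.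

Step 10
Reactants: 21 (2S)-6,8-diallyl-5,7-dihydroxy-2-[7-(methoxymethoxy)-2,2-dimethyl-2H-chromen-6-yl]chroman-4-one
Product: 22 (2S)-6,8-diallyl-5,7-dihydroxy-2-(7-hydroxy-2,2-dimethyl-2H-chromen-6-yl)chroman-4-one
Conditions: 3 M aq HCl, MeOH, 40 °C, stopped at full conversion
Reagents that add atoms: none
Why: Acid-catalysed acetal exchange with methanol frees the phenol, and at this stage the side chains are monosubstituted allyl groups that cannot form stabilised cations, so cyclisation onto the flanking phenols is not expected and C2 is exposed only to brief, mild acid.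

Step 11
Reactants: 22 (2S)-6,8-diallyl-5,7-dihydroxy-2-(7-hydroxy-2,2-dimethyl-2H-chromen-6-yl)chroman-4-one; 23 2-methylbut-2-ene
Product: 24 euchrenone a3, (2S)-5,7-dihydroxy-2-(7-hydroxy-2,2-dimethyl-2H-chromen-6-yl)-6,8-bis(3-methylbut-2-en-1-yl)chroman-4-one
Conditions: 23 (large excess), second-generation Grubbs catalyst (H2IMes)(PCy3)Cl2Ru=CHPh (10 mol %), CH2Cl2, 40 °C, sealed tube
Reagents that add atoms: none
Why: Olefin cross-metathesis exchanges the terminal CH2 of each allyl group for the isopropylidene unit of the excess trisubstituted alkene, the prenyl olefins formed are too hindered to react further, and the cis-disubstituted chromene alkene next to its quaternary carbon should stay out of the catalytic cycle under these neutral conditions.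

Compound list
1 | 2,4,6-trihydroxyacetophenone | CC(=O)c1c(O)cc(O)cc1O | starting material
2 | allyl bromide | C=CCBr | starting material
3 | 1-[2,4-bis(allyloxy)-6-hydroxyphenyl]ethan-1-one | CC(=O)c1c(O)cc(OCC=C)cc1OCC=C | intermediate
4 | N,N-dimethylformamide dimethyl acetal | COC(OC)N(C)C | starting material
5 | (E)-1-[2,4-bis(allyloxy)-6-hydroxyphenyl]-3-(dimethylamino)prop-2-en-1-one | CN(C)/C=C/C(=O)c1c(O)cc(OCC=C)cc1OCC=C | intermediate
6 | 5,7-bis(allyloxy)-4H-chromen-4-one | O=c1ccoc2cc(OCC=C)cc(OCC=C)c12 | intermediate
7 | 4-bromoresorcinol | Oc1ccc(Br)c(O)c1 | starting material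
8 | 3-methylbut-2-enoic acid | CC(C)=CC(=O)O | starting material
9 | 1-(5-bromo-2,4-dihydroxyphenyl)-3-methylbut-2-en-1-one | CC(C)=CC(=O)c1cc(Br)c(O)cc1O | intermediate
10 | 6-bromo-7-hydroxy-2,2-dimethylchroman-4-one | CC1(C)CC(=O)c2cc(Br)c(O)cc2O1 | intermediate
11 | 6-bromo-7-(methoxymethoxy)-2,2-dimethylchroman-4-one | COCOc1cc2OC(C)(C)CC(=O)c2cc1Br | intermediate
12 | racemic 6-bromo-7-(methoxymethoxy)-2,2-dimethylchroman-4-ol | COCOc1cc2OC(C)(C)CC(O)c2cc1Br | intermediate
13 | racemic 6-bromo-7-(methoxymethoxy)-2,2-dimethylchroman-4-yl methanesulfonate | COCOc1cc2OC(C)(C)CC(OS(C)(=O)=O)c2cc1Br | intermediate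
14 | 6-bromo-7-(methoxymethoxy)-2,2-dimethyl-2H-chromene | COCOc1cc2OC(C)(C)C=Cc2cc1Br | intermediate
15 | [7-(methoxymethoxy)-2,2-dimethyl-2H-chromen-6-yl]lithium | [Li]c1cc2C=CC(C)(C)Oc2cc1OCOC | intermediate
16 | lithium triisopropoxy[7-(methoxymethoxy)-2,2-dimethyl-2H-chromen-6-yl]borate | [Li+].CC(C)O[B-](OC(C)C)(OC(C)C)c1cc2C=CC(C)(C)Oc2cc1OCOC | intermediate
17 | [7-(methoxymethoxy)-2,2-dimethyl-2H-chromen-6-yl]boronic acid | COCOc1cc2OC(C)(C)C=Cc2cc1B(O)O | intermediate
18 | (2S)-5,7-bis(allyloxy)-2-[7-(methoxymethoxy)-2,2-dimethyl-2H-chromen-6-yl]chroman-4-one | C=CCOc1cc2c(c(OCC=C)c1)C(=O)C[C@@H](c1cc3c(cc1OCOC)OC(C)(C)C=C3)O2 | intermediate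
19 | (2S)-6-allyl-7-(allyloxy)-5-hydroxy-2-[7-(methoxymethoxy)-2,2-dimethyl-2H-chromen-6-yl]chroman-4-one | C=CCOc1cc2c(c(O)c1CC=C)C(=O)C[C@@H](c1cc3c(cc1OCOC)OC(C)(C)C=C3)O2 | intermediate
20 | (2S)-8-allyl-5-(allyloxy)-7-hydroxy-2-[7-(methoxymethoxy)-2,2-dimethyl-2H-chromen-6-yl]chroman-4-one | C=CCOc1cc(O)c(CC=C)c2c1C(=O)C[C@@H](c1cc3c(cc1OCOC)OC(C)(C)C=C3)O2 | intermediate
21 | (2S)-6,8-diallyl-5,7-dihydroxy-2-[7-(methoxymethoxy)-2,2-dimethyl-2H-chromen-6-yl]chroman-4-one | C=CCc1c(O)c(CC=C)c2c(c1O)C(=O)C[C@@H](c1cc3c(cc1OCOC)OC(C)(C)C=C3)O2 | intermediate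
22 | (2S)-6,8-diallyl-5,7-dihydroxy-2-(7-hydroxy-2,2-dimethyl-2H-chromen-6-yl)chroman-4-one | C=CCc1c(O)c(CC=C)c2c(c1O)C(=O)C[C@@H](c1cc3c(cc1O)OC(C)(C)C=C3)O2 | intermediate
23 | 2-methylbut-2-ene | CC=C(C)C | starting material
24 | euchrenone a3, (2S)-5,7-dihydroxy-2-(7-hydroxy-2,2-dimethyl-2H-chromen-6-yl)-6,8-bis(3-methylbut-2-en-1-yl)chroman-4-one | CC(C)=CCc1c(O)c(CC=C(C)C)c2c(c1O)C(=O)C[C@@H](c1cc3c(cc1O)OC(C)(C)C=C3)O2 | target

Total step count: 11
Longest linear sequence: 9 steps (steps 3 to 11, from 4-bromoresorcinol 7); the chromone branch (steps 1 and 2) joins at step 8.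

Steps most likely to fail

Step 9. The temperature needed for two consecutive sigmatropic shifts may erode the C2 configuration through reversible thermal opening of ring C. It may also degrade the chromene or the acetal, or leave the second shift incomplete. The fallback moves the rearrangement to a stage without a stereocentre. It sets out from chromone 6, which on heating in 1,2-dichlorobenzene at 190 °C should give 6,8-diallyl-5,7-dihydroxy-4H-chromen-4-one F1 by the same double Claisen process. Both phenols are then capped with NaH and MOMCl in DMF to give 6,8-diallyl-5,7-bis(methoxymethoxy)-4H-chromen-4-one F2. Conjugate addition of boronic acid 17 under the conditions of step 8 should give (2S)-6,8-diallyl-5,7-bis(methoxymethoxy)-2-[7-(methoxymethoxy)-2,2-dimethyl-2H-chromen-6-yl]chroman-4-one F3. Treatment with aq HCl in MeOH at 40 °C removes all three acetals and the route is rejoined at 22.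

Step 8. Protodeboronation of the electron-rich ortho-alkoxy arylboronic acid may outrun transmetalation. Insertion into the electron-rich 5,7-dialkoxychromone may be slow, facial discrimination may suffer with the ortho-substituted aryl group, or hydroxide may open ring C of the product. The fallback builds the flavanone through a chalcone and resolves it. It sets out from bromochromene 14, which by bromine–lithium exchange (n-BuLi, THF, −78 °C) and quenching with DMF gives 7-(methoxymethoxy)-2,2-dimethyl-2H-chromene-6-carbaldehyde F4. Claisen–Schmidt condensation with acetophenone 3 (KOH, EtOH, rt) gives (E)-1-[2,4-bis(allyloxy)-6-hydroxyphenyl]-3-[7-(methoxymethoxy)-2,2-dimethyl-2H-chromen-6-yl]prop-2-en-1-one F5. Oxa-Michael cyclisation with NaOAc in EtOH at reflux gives racemic 5,7-bis(allyloxy)-2-[7-(methoxymethoxy)-2,2-dimethyl-2H-chromen-6-yl]chroman-4-one F6. Preparative HPLC on an amylose tris(3,5-dimethylphenylcarbamate) stationary phase separates the enantiomers, and the route is rejoined at 18.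

Step 11. Ruthenium hydride species may migrate the allyl double bonds into conjugation, the chelating phenols may sequester the catalyst, or exchange may stop after one of the two sites. The fallback masks the phenols during the metathesis. It sets out from 22, which with Ac2O, pyridine and catalytic DMAP at 0 °C gives (2S)-2-(7-acetoxy-2,2-dimethyl-2H-chromen-6-yl)-6,8-diallyl-4-oxochroman-5,7-diyl diacetate F7. Cross-metathesis with 23 under the conditions of step 11 should give (2S)-2-(7-acetoxy-2,2-dimethyl-2H-chromen-6-yl)-6,8-bis(3-methylbut-2-en-1-yl)-4-oxochroman-5,7-diyl diacetate F8. Near-neutral methanolysis of the aryl acetates (NH4OAc, MeOH/H2O, rt) returns the route at 24.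

Further compounds
F1 | step 9 | 6,8-diallyl-5,7-dihydroxy-4H-chromen-4-one | O=c1ccoc2c(CC=C)c(O)c(CC=C)c(O)c12
F2 | step 9 | 6,8-diallyl-5,7-bis(methoxymethoxy)-4H-chromen-4-one | O=c1ccoc2c(CC=C)c(OCOC)c(CC=C)c(OCOC)c12
F3 | step 9 | (2S)-6,8-diallyl-5,7-bis(methoxymethoxy)-2-[7-(methoxymethoxy)-2,2-dimethyl-2H-chromen-6-yl]chroman-4-one | C=CCc1c(OCOC)c(CC=C)c2c(c1OCOC)C(=O)C[C@@H](c1cc3c(cc1OCOC)OC(C)(C)C=C3)O2
F4 | step 8 | 7-(methoxymethoxy)-2,2-dimethyl-2H-chromene-6-carbaldehyde | COCOc1cc2OC(C)(C)C=Cc2cc1C=O
F5 | step 8 | (E)-1-[2,4-bis(allyloxy)-6-hydroxyphenyl]-3-[7-(methoxymethoxy)-2,2-dimethyl-2H-chromen-6-yl]prop-2-en-1-one | C=CCOc1cc(O)c(C(=O)/C=C/c2cc3C=CC(C)(C)Oc3cc2OCOC)c(OCC=C)c1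
F6 | step 8 | racemic 5,7-bis(allyloxy)-2-[7-(methoxymethoxy)-2,2-dimethyl-2H-chromen-6-yl]chroman-4-one | C=CCOc1cc2c(c(OCC=C)c1)C(=O)CC(c1cc3c(cc1OCOC)OC(C)(C)C=C3)O2
F7 | step 11 | (2S)-2-(7-acetoxy-2,2-dimethyl-2H-chromen-6-yl)-6,8-diallyl-4-oxochroman-5,7-diyl diacetate | C=CCc1c(OC(C)=O)c(CC=C)c2c(c1OC(C)=O)C(=O)C[C@@H](c1cc3c(cc1OC(C)=O)OC(C)(C)C=C3)O2
F8 | step 11 | (2S)-2-(7-acetoxy-2,2-dimethyl-2H-chromen-6-yl)-6,8-bis(3-methylbut-2-en-1-yl)-4-oxochroman-5,7-diyl diacetate | CC(C)=CCc1c(OC(C)=O)c(CC=C(C)C)c2c(c1OC(C)=O)C(=O)C[C@@H](c1cc3c(cc1OC(C)=O)OC(C)(C)C=C3)O2
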